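## Structural features

Bromoiesol B (17) is built from three benzene rings in a row and has no stereocentre. The two diaryl ether oxygens sit on neighbouring carbons of the central ring B, so ring B is a catechol diether with two different aryl groups. Ring B is numbered here from the carbon bearing the oxygen to ring A (C1) to the carbon bearing the oxygen to ring C (C2); C3, C4 and C5 carry bromine and C6 carries the only hydrogen. Ring A is a 3,5-dibromophenol bound through its C2, and ring C is a 4-bromo-2-iodophenyl group. The only stereocentres in the plan are the two adjacent cis ring-fusion carbons of cycloadduct 8, and they vanish on aromatisation. The fragile groups are the C–I bond (reduction, low-valent metals, light, strong peracid), the six C–Br bonds (no organolithium or hot palladium/copper chemistry once the rings are joined), the free phenol, and the electron-poor catechol intermediate, which oxidises in basic air. The real difficulty is the contiguous Br–Br–Br–H–O–O pattern of ring B together with telling its two oxygens apart: they differ only in their neighbour (Br on C3 against H on C6) and, by substituent increments, by less than one pKa unit. The key step uses the fact that C3–C6 of ring B (Br, Br, Br, H) are the four diene carbons of a 2,3,4-tribromothiophene 1,1-dioxide, while C1 and C2 with their oxygens are the two carbons of vinylene carbonate.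

## Logic of the disconnections

17 ⇒ 15 (through 16). The C–O bond of the free hydroxyl on ring A is exchanged for a C–C bond to a formyl carbon. The cut is made there because a formyl group at that position is what activates ring A for ether formation, and it keeps ring A free of a second nucleophilic oxygen until the end. The gain is that no protecting group is needed. The demand is a peracid oxidation in which the aryl group, not hydrogen, migrates, and which leaves the iodide intact after work-up.

15 ⇒ 14. The C2–I bond of ring C is cut. In 14, ring C is the only ring with a C–H ortho to an ether oxygen that is not further deactivated, its para position is blocked by bromine and its two ortho positions are equivalent. The gain is that ring C becomes a plain 4-bromophenyl group. The demand is one site-selective electrophilic iodination.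

14 ⇒ 12 + 13. The bond between the oxygen on C2 of ring B and C1 of ring C is cut. The oxygen flanked by bromine is the crowded one, so it is arylated second, when no choice of oxygen remains. The gain is a purchasable partner, 13. The demand is a C–O coupling at room temperature that tolerates C–Br and CHO and uses a base too weak to let ring A migrate between the oxygens.

12 ⇒ 10 + 11. The bond between the oxygen on C1 of ring B and C2 of ring A is cut. Ring A then arrives with both bromines in place, by addition–elimination at the C–F bond of 11. The gain is convergence. The demand is a choice between the two hydroxyls of 10; this is left to steric hindrance and to reversibility, not to the small acidity difference.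

10 ⇒ 9 ⇒ 8. No skeletal bond is cut: the carbonyl bridge between the two oxygens is restored and two hydrogens are returned to C1 and C2 of ring B. This converts the arene into the cyclohexadiene that a cycloaddition can deliver. The demand is a dehydrogenation that does not eliminate one of the oxygens.

8 ⇒ 5 + 6 (through 7). The bonds C1–C6 and C2–C3 of ring B are cut and an SO2 bridge is reinstated between C3 and C6. The diene then fixes the three bromines and the hydrogen, and the dienophile supplies both oxygens. The gain is that no bromination of a catechol has to be selective. The demand is that cross-cycloaddition outruns self-cycloaddition of 5.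

5 ⇒ 3 ⇒ 1 (through 4 and 2). Two S–O bonds are removed and the C–H of 3 is traced back to a C–Br of 1. The gain is a cheap, symmetric starting material. The demands are a single bromine–lithium exchange and the oxidation of an electron-poor thiophene.

## Other disconnections considered

Alternative 1: The cut falls on ring C, at the bond from its C1 to the ether oxygen and at its C2–I bond. In the forward direction fluoride would release the aryne from silyl triflate A3, the phenoxide of the tribromoguaiacol A2 would add, and the ortho aryl anion would be quenched by an electrophilic iodine donor to give A1. O-demethylation and attachment of ring A would follow.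
- In its favour: two bonds of ring C would form in one metal-free step at room temperature, and iodine would enter without a later substitution. The methyl group of A2 distinguishes the two oxygens of ring B from the start, and A2 should be available by exhaustive bromination of guaiacol.
- Against it here: the bromine of the aryne is remote from the reacting carbons, so the inductive bias that should place oxygen para to bromine is weak, and formation of both regioisomeric ethers has to be expected. The di-ortho-substituted, weakly nucleophilic phenoxide of A2 may also lose out to proton capture by the aryl anion. The bromine pattern of A2 would depend on directing effects, which the chosen plan avoids by construction.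
- Comparison: on differentiation of the oxygens and on step count to the B–C half, this alternative is the better plan. On tolerance of aryl bromides the two are equal. On positional certainty at ring C the chosen plan is stronger, because steps 7 and 8 each have only one reasonable position.

Alternative 2: The cut removes two C–C bonds of ring A, so that its oxygen-bearing C2 and its later hydroxyl carbon become the two alkyne carbons of A6. In the forward direction A6 would add across C3 and C6 of pyrone A5, the bicyclic lactone would lose CO2 to give boronate A4, and oxidation of the C–B bond would give 17.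
- In its favour: both bromines of ring A come from the pyrone. Polarity matching supports the needed orientation (the boron-bearing alkyne carbon is the nucleophilic one, C6 of the pyrone the electrophilic one).
- Equal or better: the arene forms directly, with no dehydrogenation step, and the final C–B oxidation would be milder and more certain than the peracid step of the chosen plan.
- Against it here: A6 must carry the whole B–C half, including the aryl iodide. The usual ways to aryloxyalkynes and alkynylboronates use organolithium bases, which would attack the C–Br and C–I bonds. Aryl ynol ethers are thermally labile, while pyrone–alkyne cycloadditions need prolonged heating. Ring A is also the one ring that can be bought fully substituted (11).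
- Comparison: the mechanism is of the same family as the chosen key step (cycloaddition, then loss of a small molecule). It leaves the pattern of ring B and the differentiation of its oxygens unsolved, and it is longer overall.

Alternative 3: The cut removes two C–C bonds of ring C. In the forward direction silyl ynol ether A9 (from A2) would add across C3 and C6 of pyrone A8 and lose CO2 to give arylsilane A7. Ipso-iododesilylation, demethylation and attachment of ring A would follow.
- In its favour: silicon fixes the position of iodine, so on positional certainty of the iodide this alternative is the equal of, or better than, the electrophilic iodination of the chosen plan. The arene again forms directly.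
- Against it here: ring C is the simplest ring and is available ready-made as 13. A9 would have to be made from a hindered phenol by base-heavy chemistry in the presence of three C–Br bonds. An unsymmetrical pyrone and an unsymmetrical alkyne with a bulky silyl group leave a regiochemical question, which the symmetric dienophile of the chosen plan does not have.
- Comparison: it spends a cycloaddition on the ring that needs it least, leaves ring B unsolved, and costs more steps. Mechanistically it is equivalent to the chosen key step.

Key step: step 3

Assumption: 1, 6, 11 and 13 and all reagents are purchased.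

Remark: the atom mapping of 5, 7 and 8 onto ring B of 17 was checked and needed no correction. The two hydroxyls of 10 are estimated to differ by about half a pKa unit, so the route does not rely on acidity to tell them apart. Compounds 7 and 8 are racemic, with one enantiomer drawn.

## Route

Step 1
Reactants: 1 tetrabromothiophene
Product: 3 2,3,4-tribromothiophene, via 3,4,5-tribromothiophen-2-yllithium 2 (not isolated)
Conditions: n-BuLi (1.0 equiv), THF, −78 °C; then H2O, −78 °C → rt
Reagents that add atoms: none
Why: Bromine–lithium exchange is fastest at an alpha carbon of a polybromothiophene, and 2 is the most stabilised anion (next to sulfur, flanked by bromine), so one equivalent at low temperature should remove exactly one alpha bromine; protonation then gives 3.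

Step 2
Reactants: 3 2,3,4-tribromothiophene
Product: 5 2,3,4-tribromothiophene 1,1-dioxide, via 2,3,4-tribromothiophene 1-oxide 4 (not isolated)
Conditions: H2O2·urea, (CF3CO)2O, MeCN/CH2Cl2, 0 °C → rt; cold aqueous wash, solution used at once
Reagents that add atoms: trifluoroperacetic acid, OOC(=O)C(F)(F)F (made in the flask from urea–hydrogen peroxide, NC(N)=O.OO, and trifluoroacetic anhydride, O=C(OC(=O)C(F)(F)F)C(F)(F)F)
Why: Sulfur oxidation of an electron-poor halothiophene needs the strongest common peracid; the S-oxide 4 is oxidised faster than 3, so the reaction should run through to the dioxide, as it does for tetrahalothiophenes.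

Step 3
Reactants: 5 2,3,4-tribromothiophene 1,1-dioxide; 6 vinylene carbonate
Product: 8 cis-4,5,6-tribromo-3a,7a-dihydro-1,3-benzodioxol-2-one (racemic), via bridged sulfone cycloadduct 7 (not isolated)
Conditions: 6 (10 equiv), BHT (1 mol %), PhMe, 90 °C, N2 sweep
Reagents that add atoms: none
Why: Dioxide 5 is a non-aromatic, electron-poor cis-diene and 6 a moderately electron-rich, strained Z-alkene, so an inverse-electron-demand Diels–Alder reaction is expected, with both new C–C bonds formed suprafacially in one event to give the 7-thianorbornene dioxide 7. Cheletropic extrusion of SO2 from 7, thermally allowed and driven by loss of a gas and of ring strain, then leaves the 1,3-cyclohexadiene 8. The closest known reaction type is the cycloaddition of tetrahalothiophene 1,1-dioxides with alkenes, whose adducts lose SO2 spontaneously to give halogenated cyclohexadienes. The six-membered carbocycle is closed by intermolecular [4+2] cycloaddition, and the one-atom sulfone bridge is then excised. The two new stereocentres C3a and C7a are cis because the Z geometry of 6, locked in its five-membered ring, is transferred stereospecifically; there is no absolute control, and both centres are destroyed in step 4. The selectivity needed is chemoselectivity for cross- over self-cycloaddition of 5 through its unsubstituted C4=C5 bond; it is secured by the large excess of 6, which cannot add to itself thermally, and by the three bromines, which slow the self-reaction. No regiochemical question arises because 6 is symmetric, so the bromines on C2, C3 and C4 of 5 and the hydrogen on C5 must end on C4, C5, C6 and C7 of 8; the endo or exo sense of 7 is irrelevant because the bridge is lost.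

Step 4
Reactants: 8 cis-4,5,6-tribromo-3a,7a-dihydro-1,3-benzodioxol-2-one
Product: 9 4,5,6-tribromo-1,3-benzodioxol-2-one
Conditions: DDQ (1.5 equiv), PhCl, 100 °C
Reagents that add atoms: none
Why: Quinone dehydrogenation of a 1,3-cyclohexadiene: DDQ abstracts hydride from a ring-fusion C–H (allylic to the diene and alpha to oxygen) and the arenium ion loses the second ring-fusion proton. The neutral, non-nucleophilic medium should keep the carbonate in place and avoid elimination of an oxygen; both stereocentres are removed.

Step 5
Reactants: 9 4,5,6-tribromo-1,3-benzodioxol-2-one
Product: 10 3,4,5-tribromobenzene-1,2-diol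
Conditions: LiOH (3 equiv), THF/H2O, 0 °C, argon; then 1 M HCl
Reagents that add atoms: none
Why: Acyl substitution at a strained cyclic diaryl carbonate with two good phenoxide leaving groups should be fast at 0 °C, far below any temperature at which hydroxide attacks C–Br; exclusion of air prevents oxidation of the catecholate to the quinone.

Step 6
Reactants: 10 3,4,5-tribromobenzene-1,2-diol; 11 3,5-dibromo-2-fluorobenzaldehyde
Product: 12 3,5-dibromo-2-(3,4,5-tribromo-2-hydroxyphenoxy)benzaldehyde
Conditions: 11 (1.0 equiv), K2CO3 (2.5 equiv), DMF, 80 °C, argon; then 1 M HCl
Reagents that add atoms: none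
Why: Nucleophilic aromatic substitution (SNAr) at the C–F bond, whose Meisenheimer adduct is stabilised by the ortho formyl group and by bromine on the other ortho and the para carbon. The oxygen on C1 of ring B (next to H6) is the less hindered and the more basic, so it should attack the doubly flanked C–F carbon first. An ether formed at the other oxygen can return by Smiles rearrangement through a spiro adduct, and the equilibrium should favour 12, whose free phenoxide is the bromine-flanked, more acidic one.

Step 7
Reactants: 12 3,5-dibromo-2-(3,4,5-tribromo-2-hydroxyphenoxy)benzaldehyde; 13 (4-bromophenyl)boronic acid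
Product: 14 3,5-dibromo-2-[3,4,5-tribromo-2-(4-bromophenoxy)phenoxy]benzaldehyde
Conditions: 13 (2.5 equiv), Cu(OAc)2 (1.5 equiv), pyridine (5 equiv), 4 Å MS, CH2Cl2, rt, dry air
Reagents that add atoms: none
Why: Chan–Lam oxidative coupling: the aryl group passes from boron to copper and the C–O bond forms by reductive elimination from a trivalent copper aryl phenoxide. Di-ortho-substituted halophenols are known substrates. At room temperature with a weak amine base the C–Br bonds and the aldehyde should be untouched and ring A should not migrate.

Step 8
Reactants: 14 3,5-dibromo-2-[3,4,5-tribromo-2-(4-bromophenoxy)phenoxy]benzaldehyde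
Product: 15 3,5-dibromo-2-[3,4,5-tribromo-2-(4-bromo-2-iodophenoxy)phenoxy]benzaldehyde
Conditions: NIS (1.05 equiv), CF3SO3H (0.2 equiv), CF3CO2H/CH2Cl2, 0 °C → rt, dark
Reagents that add atoms: N-iodosuccinimide, O=C1CCC(=O)N1I
Why: Electrophilic aromatic iodination with acid-activated NIS. Ring A has no C–H ortho or para to oxygen and carries CHO and two bromines, and the single C–H of ring B is flanked by bromine on a ring with three bromines, so ring C should react first. Its para position is blocked and its two ortho positions are equivalent; the first iodine deactivates the ring towards a second.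

Step 9
Reactants: 15 3,5-dibromo-2-[3,4,5-tribromo-2-(4-bromo-2-iodophenoxy)phenoxy]benzaldehyde
Product: 17 bromoiesol B (3,5-dibromo-2-[3,4,5-tribromo-2-(4-bromo-2-iodophenoxy)phenoxy]phenol), via aryl formate 16 (not isolated)
Conditions: mCPBA (2 equiv), CH2Cl2, rt; aq. Na2S2O3 wash; then Et3N (cat.), MeOH, rt
Reagents that add atoms: meta-chloroperbenzoic acid, OOC(=O)c1cccc(Cl)c1
Why: Baeyer–Villiger (Dakin-type) oxidation: the ortho aryloxy oxygen assists aryl migration in the Criegee intermediate, as is known for brominated 2-aryloxybenzaldehydes, giving formate 16, which methanol cleaves. The thiosulfate wash returns any trivalent iodine species formed at ring C to the aryl iodide.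

## Compound list

1 | tetrabromothiophene | Brc1sc(Br)c(Br)c1Br | starting material
2 | 3,4,5-tribromothiophen-2-yllithium | [Li]c1sc(Br)c(Br)c1Br | intermediate (not isolated)
3 | 2,3,4-tribromothiophene | Brc1csc(Br)c1Br | intermediate
4 | 2,3,4-tribromothiophene 1-oxide (pyramidal sulfur, inverting; no descriptor) | O=S1C=C(Br)C(Br)=C1Br | intermediate (not isolated)
5 | 2,3,4-tribromothiophene 1,1-dioxide | O=S1(=O)C=C(Br)C(Br)=C1Br | intermediate
6 | vinylene carbonate (1,3-dioxol-2-one) | O=C1OC=CO1 | starting material
7 | 4,5,6-tribromo-3a,4,7,7a-tetrahydro-4,7-epithio-1,3-benzodioxol-2-one 8,8-dioxide (bridged sulfone cycloadduct; racemic, endo adduct drawn) | O=C1O[C@@H]2[C@H](O1)[C@]3(Br)C(Br)=C(Br)[C@H]2S3(=O)=O | intermediate (not isolated)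
8 | cis-4,5,6-tribromo-3a,7a-dihydro-1,3-benzodioxol-2-one (racemic, one enantiomer drawn) | O=C1O[C@H]2C=C(Br)C(Br)=C(Br)[C@H]2O1 | intermediate
9 | 4,5,6-tribromo-1,3-benzodioxol-2-one | O=C1Oc2cc(Br)c(Br)c(Br)c2O1 | intermediate
10 | 3,4,5-tribromobenzene-1,2-diol | Oc1cc(Br)c(Br)c(Br)c1O | intermediate
11 | 3,5-dibromo-2-fluorobenzaldehyde | O=Cc1cc(Br)cc(Br)c1F | starting material
12 | 3,5-dibromo-2-(3,4,5-tribromo-2-hydroxyphenoxy)benzaldehyde | O=Cc1cc(Br)cc(Br)c1Oc1cc(Br)c(Br)c(Br)c1O | intermediate
13 | (4-bromophenyl)boronic acid | OB(O)c1ccc(Br)cc1 | starting material
14 | 3,5-dibromo-2-[3,4,5-tribromo-2-(4-bromophenoxy)phenoxy]benzaldehyde | O=Cc1cc(Br)cc(Br)c1Oc1cc(Br)c(Br)c(Br)c1Oc1ccc(Br)cc1 | intermediate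
15 | 3,5-dibromo-2-[3,4,5-tribromo-2-(4-bromo-2-iodophenoxy)phenoxy]benzaldehyde | O=Cc1cc(Br)cc(Br)c1Oc1cc(Br)c(Br)c(Br)c1Oc1ccc(Br)cc1I | intermediate
16 | 3,5-dibromo-2-[3,4,5-tribromo-2-(4-bromo-2-iodophenoxy)phenoxy]phenyl formate | O=COc1cc(Br)cc(Br)c1Oc1cc(Br)c(Br)c(Br)c1Oc1ccc(Br)cc1I | intermediate (not isolated)
17 | bromoiesol B, 3,5-dibromo-2-[3,4,5-tribromo-2-(4-bromo-2-iodophenoxy)phenoxy]phenol | Oc1cc(Br)cc(Br)c1Oc1cc(Br)c(Br)c(Br)c1Oc1ccc(Br)cc1I | target

## Step count and least certain steps

Total step count: 9. Longest linear sequence: 9 steps (1 → 17); 6, 11 and 13 are purchased and enter directly.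

Step 3 (key step). What may go wrong: 5 may add to itself through its unsubstituted C4=C5 bond, or decay, before the rather sluggish dienophile 6 reacts, and 6 may polymerise on heating. Fallback: the free alpha carbon is blocked by silicon, which is removed again once the ring is aromatic. Setting out from 1, the lithium compound 2 is quenched with Me3SiCl instead of water to give (3,4,5-tribromothiophen-2-yl)trimethylsilane F1. Peracid oxidation, through the S-oxide F2, gives 2,3,4-tribromo-5-(trimethylsilyl)thiophene 1,1-dioxide F3, a fully substituted dioxide that should be storable and can be heated longer with 6. Cycloaddition through the bridged sulfone F4 and loss of SO2 gives cis-4,5,6-tribromo-7-(trimethylsilyl)-3a,7a-dihydro-1,3-benzodioxol-2-one F5, and DDQ gives 4,5,6-tribromo-7-(trimethylsilyl)-1,3-benzodioxol-2-one F6. Hydrolysis with LiOH gives 3,4,5-tribromo-6-(trimethylsilyl)benzene-1,2-diol F7, and ipso-protonation with CF3CO2H, ortho to a hydroxyl, removes silicon. The route is rejoined at 10.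

Step 4. What may go wrong: hydride abstraction from a diene carrying three bromines may be slow, and traces of acid or base at high temperature may instead trigger elimination of one oxygen with loss of CO2. Fallback: oxidation at oxygen in place of dehydrogenation at carbon. Setting out from 8, cold LiOH hydrolysis gives cis-3,4,5-tribromocyclohexa-3,5-diene-1,2-diol F8. Oxidation of one allylic carbinol (MnO2, CH2Cl2, or Dess–Martin periodinane) gives 3,4,5-tribromo-6-hydroxycyclohexa-2,4-dien-1-one F9, which is the keto tautomer of the catechol and should enolise at once. A dithionite wash reverses any over-oxidation to the quinone. The route is rejoined at 10.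

Step 6. What may go wrong: arylation at the bromine-flanked oxygen, arylation of both oxygens, or incomplete equilibration between the two mono-ethers. Fallback: the choice of oxygen is moved to a silylation with a far larger steric bias, and ring C is attached before ring A. Setting out from 10, TBDPSCl and imidazole (DMF, 0 °C) should silylate the unhindered oxygen to give 2,3,4-tribromo-6-[(tert-butyldiphenylsilyl)oxy]phenol F10. Chan–Lam coupling with 13 gives tert-butyl(diphenyl)[3,4,5-tribromo-2-(4-bromophenoxy)phenoxy]silane F11, and fluoride frees 3,4,5-tribromo-2-(4-bromophenoxy)phenol F12. Its only hydroxyl then displaces fluoride from 11 (K2CO3, DMF); with the other oxygen already carrying a non-activated aryl group, no migration is possible. The route is rejoined at 14.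

Step 7. What may go wrong: slow coupling at a crowded, weakly nucleophilic phenoxide, while protodeboronation and homocoupling use up 13. Fallback: metal-free arylation by ligand coupling at trivalent iodine. Setting out from 12, the potassium phenoxide (t-BuOK, THF) is treated with bis(4-bromophenyl)iodonium triflate at rt to 40 °C. The route is rejoined at 14; no new compound is made.

Step 8. What may go wrong: iodination at C6 of ring B, a second iodination of ring C, or incomplete conversion under conditions mild enough to stay selective. Fallback: the position of iodine is fixed by a nitro group, replacing steps 7 and 8. Setting out from 12, SNAr with 4-bromo-1-fluoro-2-nitrobenzene (Cs2CO3, DMSO, at the lowest temperature that gives conversion, to limit migration of ring A) gives 3,5-dibromo-2-[3,4,5-tribromo-2-(4-bromo-2-nitrophenoxy)phenoxy]benzaldehyde F13. Reduction with SnCl2·2H2O gives 2-[2-(2-amino-4-bromophenoxy)-3,4,5-tribromophenoxy]-3,5-dibromobenzaldehyde F14, which is used crude. Diazotisation (NaNO2, H2SO4/AcOH) gives 5-bromo-2-[2,3,4-tribromo-6-(2,4-dibromo-6-formylphenoxy)phenoxy]benzenediazonium hydrogen sulfate F15, and KI replaces the diazonium group in a Sandmeyer-type iodination. The route is rejoined at 15.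

## Further compounds

F1 | step 3 | (3,4,5-tribromothiophen-2-yl)trimethylsilane | C[Si](C)(C)c1sc(Br)c(Br)c1Br
F2 | step 3 | 2,3,4-tribromo-5-(trimethylsilyl)thiophene 1-oxide | C[Si](C)(C)C1=C(Br)C(Br)=C(Br)S1=O
F3 | step 3 | 2,3,4-tribromo-5-(trimethylsilyl)thiophene 1,1-dioxide | C[Si](C)(C)C1=C(Br)C(Br)=C(Br)S1(=O)=O
F4 | step 3 | 4,5,6-tribromo-7-(trimethylsilyl)-3a,4,7,7a-tetrahydro-4,7-epithio-1,3-benzodioxol-2-one 8,8-dioxide (racemic, endo adduct drawn) | O=C1O[C@@H]2[C@H](O1)[C@]3(Br)C(Br)=C(Br)[C@@]2([Si](C)(C)C)S3(=O)=O
F5 | step 3 | cis-4,5,6-tribromo-7-(trimethylsilyl)-3a,7a-dihydro-1,3-benzodioxol-2-one (racemic) | O=C1O[C@H]2C([Si](C)(C)C)=C(Br)C(Br)=C(Br)[C@H]2O1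
F6 | step 3 | 4,5,6-tribromo-7-(trimethylsilyl)-1,3-benzodioxol-2-one | O=C1Oc2c(O1)c(Br)c(Br)c(Br)c2[Si](C)(C)C
F7 | step 3 | 3,4,5-tribromo-6-(trimethylsilyl)benzene-1,2-diol | C[Si](C)(C)c1c(O)c(O)c(Br)c(Br)c1Br
F8 | step 4 | cis-3,4,5-tribromocyclohexa-3,5-diene-1,2-diol (racemic) | O[C@H]1C=C(Br)C(Br)=C(Br)[C@H]1O
F9 | step 4 | 3,4,5-tribromo-6-hydroxycyclohexa-2,4-dien-1-one (racemic, one enantiomer drawn) | O=C1C=C(Br)C(Br)=C(Br)[C@H]1O
F10 | step 6 | 2,3,4-tribromo-6-[(tert-butyldiphenylsilyl)oxy]phenol | Oc1c(Br)c(Br)c(Br)cc1O[Si](c1ccccc1)(c1ccccc1)C(C)(C)C
F11 | step 6 | tert-butyl(diphenyl)[3,4,5-tribromo-2-(4-bromophenoxy)phenoxy]silane | CC(C)(C)[Si](Oc1cc(Br)c(Br)c(Br)c1Oc1ccc(Br)cc1)(c1ccccc1)c1ccccc1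
F12 | step 6 | 3,4,5-tribromo-2-(4-bromophenoxy)phenol | Oc1cc(Br)c(Br)c(Br)c1Oc1ccc(Br)cc1
F0 | step 7 | none | none
F13 | step 8 | 3,5-dibromo-2-[3,4,5-tribromo-2-(4-bromo-2-nitrophenoxy)phenoxy]benzaldehyde | O=Cc1cc(Br)cc(Br)c1Oc1cc(Br)c(Br)c(Br)c1Oc1ccc(Br)cc1[N+](=O)[O-]
F14 | step 8 | 2-[2-(2-amino-4-bromophenoxy)-3,4,5-tribromophenoxy]-3,5-dibromobenzaldehyde | Nc1cc(Br)ccc1Oc1c(Br)c(Br)c(Br)cc1Oc1c(Br)cc(Br)cc1C=O
F15 | step 8 | 5-bromo-2-[2,3,4-tribromo-6-(2,4-dibromo-6-formylphenoxy)phenoxy]benzenediazonium hydrogen sulfate | O=Cc1cc(Br)cc(Br)c1Oc1cc(Br)c(Br)c(Br)c1Oc1ccc(Br)cc1[N+]#N.OS(=O)(=O)[O-]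
A1 | alternative 1 | 1,2,3-tribromo-4-(4-bromo-2-iodophenoxy)-5-methoxybenzene | COc1cc(Br)c(Br)c(Br)c1Oc1ccc(Br)cc1I
A2 | alternative 1 | 4,5,6-tribromo-2-methoxyphenol (4,5,6-tribromoguaiacol) | COc1cc(Br)c(Br)c(Br)c1O
A3 | alternative 1 | 4-bromo-2-(trimethylsilyl)phenyl trifluoromethanesulfonate | C[Si](C)(C)c1cc(Br)ccc1OS(=O)(=O)C(F)(F)F
A4 | alternative 2 | 2-{3,5-dibromo-2-[3,4,5-tribromo-2-(4-bromo-2-iodophenoxy)phenoxy]phenyl}-4,4,5,5-tetramethyl-1,3,2-dioxaborolane | CC1(C)OB(c2cc(Br)cc(Br)c2Oc2cc(Br)c(Br)c(Br)c2Oc2ccc(Br)cc2I)OC1(C)C
A5 | alternative 2 | 3,5-dibromo-2H-pyran-2-one | O=C1OC=C(Br)C=C1Br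
A6 | alternative 2 | 2-{[3,4,5-tribromo-2-(4-bromo-2-iodophenoxy)phenoxy]ethynyl}-4,4,5,5-tetramethyl-1,3,2-dioxaborolane | CC1(C)OB(C#COc2cc(Br)c(Br)c(Br)c2Oc2ccc(Br)cc2I)OC1(C)C
A7 | alternative 3 | [5-bromo-2-(2,3,4-tribromo-6-methoxyphenoxy)phenyl]trimethylsilane | COc1cc(Br)c(Br)c(Br)c1Oc1ccc(Br)cc1[Si](C)(C)C
A8 | alternative 3 | 5-bromo-2H-pyran-2-one | O=C1OC=C(Br)C=C1
A9 | alternative 3 | trimethyl[(2,3,4-tribromo-6-methoxyphenoxy)ethynyl]silane | COc1cc(Br)c(Br)c(Br)c1OC#C[Si](C)(C)C
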